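The readings stem from a simulated flask on assumed constants.

Which of the four flasks holds the most complex with one exchanged at 10 h?

| flask | starting complex | incoming ligand | remark | time |
|---|---|---|---|---|
| eta | 11 mM | 0.95 equiv | run made earlier |  |
| zeta | 11 mM | 0.47 equiv | run made earlier |  |
| delta | 11 mM | 0.71 equiv | run made earlier |  |
| Friday's | 11 mM | 0.950 equiv (in portions, 4, over 6.0 h) | first portion at the start, last at 6.0 h | 10 h |
| Tuesday's | 11 mM | 0.950 equiv (fed, over 6.0 h) | all else is in the flask from the start; the feed brings no volume worth counting | 10 h |
| Monday's | 11 mM (fed, over 6.0 h) | 0.950 equiv | all else is in the flask from the start; the feed brings no volume worth counting | 10 h |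
| Sunday's | 11 mM | 0.950 equiv | everything together at the start | 10 h |

| run | time / h | complex with one exchanged / % |
|---|---|---|
| eta | 1.50 | 15 |
| eta | 3.00 | 30 |
| eta | 5.00 | 35 |
| eta | 6.00 | 37 |
| eta | 8.00 | 44 |
| eta | 10.0 | 47 |
| zeta | 0.500 | 3 |
| zeta | 0.833 | 3 |
| zeta | 1.33 | 6 |
| zeta | 2.00 | 13 |
| zeta | 4.00 | 18 |
| zeta | 6.00 | 24 |
| delta | 0.417 | 6 |
| delta | 1.33 | 10 |
| delta | 2.00 | 14 |
| delta | 3.00 | 17 |
| delta | 5.00 | 29 |
| delta | 6.00 | 29 |

(each reading ± 1.5 percentage points)

* the flask with the highest amount of complex with one exchanged, in percent of the starting complex charged ("all alike" if they lie within 1.5 percentage points) (Friday's / Tuesday's / Monday's / Sunday's / all alike)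
* final complex with one exchanged, as a percentage of the starting complex charged, in Friday's
* final complex with one exchanged, as a percentage of the starting complex charged, in Tuesday's
* final complex with one exchanged, as a percentage of the starting complex charged, in Monday's
* final complex with one exchanged, as a percentage of the starting complex charged, in Sunday's

- the analysis behind the earlier runs scatters by 1.5 percentage points, standard deviation

To whoever takes over the bench: count clocks. The earlier runs start at rates that go with the ligand charge, so take the rate as c of starting complex times c of incoming ligand. The two are charged nearly equal here. The eta run shows 30% made at 3.00 h, and if you count that reading as what has reacted, it gives the clock, the time in which half the starting complex is gone at these charges (second-order half-life): 7.00 h. If the two are taken as equal and as used one for one, the part of starting complex left after any time is one over (one plus the clocks run).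

When you come to Sunday's flask, 1.43 clocks will have run, so expect 41.2% of the starting complex left. In the other three flasks, the fed partner has on average half of its charge delivered during the 6.0 h of feeding, and Friday's 4 portions average the same. I therefore count 7.00 h of full-strength time for those three, less than the 10 h of Sunday's flask, and that count leaves 50.0% of their starting complex. My reckoning puts Sunday's ahead by 8.8 percentage points in starting complex used. Leave the feeds as set, since the reckoning counts on their length.

The forecast also says Sunday's, with 41.5%, 40.5%, 39% and 47.5% in the order Friday's, Tuesday's, Monday's, Sunday's, on the ground that feeding “delays the time the two spend together”.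

The flasks give 39.7%, 40.0%, 39.0% and 45.0%, in the same order, so Sunday's is highest.

    starting complex + incoming ligand → leaving ligand + complex with one exchanged (k = 13.0 /M/h)
    complex with one exchanged + incoming ligand → leaving ligand + complex with two exchanged (k = 5.40 /M/h)
    complex with two exchanged + incoming ligand → leaving ligand + complex with three exchanged (k = 32.0 /M/h)
    complex with three exchanged + incoming ligand → leaving ligand + complex with four exchanged (k = 17.0 /M/h)

In Sunday's flask at 2.75 h, complex with one exchanged is made faster than it is used up, by a factor of 7.03. Starting complex left at the end is 46% in Sunday's and 54% in Tuesday's, above the clock's 41.2% and 50.0%, but the gap of 7.8 points stands near the reckoned 8.8 points.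

Read Sunday's flask at 4.0 h instead: the clock leaves 63.6% of the starting complex, and the flask holds 65.6% of it.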